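In a one-step world, solid substrate would give target and there would be no isomer of the product. Tuesday's run refused that: at 20.0 s the isomer's share of isomer plus target already stood at 31.5 %.

- Tuesday's: solid substrate 0.92 M; free catalyst 36 mM; run made earlier
- flask: solid substrate 0.92 M; free catalyst 18 mM; time 8.0 min

- Tuesday's (time / s: isomer of the product / %, target / %): 20.0: 3.4, 7.4; 40.0: 13.3, 13.1; 60.0: 22.2, 14.6; 80.0: 33.6, 16.7; 90.0: 39.8, 17.2

(scatter of a reading: 0.5 percentage points)

- given per volume of solution although it is solid: solid substrate
- the analysis behind the earlier runs scatters by 0.5 percentage points, standard deviation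
- at the start none of the solid substrate is in solution
- no earlier run changes the charge of free catalyst; that part of a forecast is a guess

1. share of isomer of the product in isomer of the product plus target at 12 s
2. share of isomer of the product in isomer of the product plus target at 8.0 min
3. which of isomer of the product and target there is more of at 8.0 min

So I added a second route beside the first and took the symmetric case as the zero of my scale: the odds ρ, isomer over target, equal to one. A fixed split would hold ρ still, but Tuesday's ρ grew with time. I therefore named τ, the crossing time at which isomer equals target, which Tuesday's reading at 40.0 s puts at 39.4 s. With time t, my rule for Tuesday's run is ρ = t/τ, so the share is t/(t+τ).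

| Tuesday, t | ρ read | t/τ |
|---|---|---|
| 20.0 s | 0.459 | 0.508 |
| 60.0 s | 1.52 | 1.52 |
| 90.0 s | 2.31 | 2.28 |

Last I added the catalyst. I guessed that the target route needs free catalyst and fades with it, while the isomer route does not, so that τ goes with the charge. For the new flask, with 18 mM, that gave τ = 19.7 s. The share then came to 37.9 % at 12 s and, far beyond the readings, 96.1 % at 8.0 min, with isomer leading.

The forecast gave 10.5 % (6 % to 20 %) at the early time, lower than mine, and 98 % at the late time, with isomer of the product leading; of the catalyst it said “That order is a guess, since no run varies the catalyst.”

The flask gave 39.6 % and 99.0 %, with isomer at 70.4 % and target at 0.697 %.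

    starting material ⇌ other conformer (K = 3.00, k = 0.0480 s⁻¹)
    starting material + free catalyst → free catalyst + target (k = 5.00 L mol⁻¹ s⁻¹)
    free catalyst + other conformer → free catalyst + isomer of the product (k = 62.0 L mol⁻¹ s⁻¹)
    solid substrate ⇌ starting material, rate k4*(cs4 - [starting material]) while solid is left; crystals form when [starting material] > cs4 (solubility = 0.710 M, k = 0.0140 s⁻¹)
    2 free catalyst → spent catalyst (k = 1.90 L mol⁻¹ s⁻¹)
    target → over-reaction product (k = 0.00900 s⁻¹)

In this flask the crossing came at 26.3 s, later than my 19.7 s. At the catalyst as charged, the pseudo-first-order constant of the target step, 0.0900 s⁻¹, stood above the forward constant of the step to other conformer, 0.048 s⁻¹; by 0.874 min in this flask the forward step to other conformer used starting material at 2.4 times the rate of the target step. For the neighbour with 0.0072 M, τ gives 7.88 s and a share of 60.4 % at 12 s. The computed share is 52.0 %, less than that, with isomer ahead.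

(The runs stem from a simulated flask for substances that don't exist, and the scatter is random.)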